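Metachromin H is cut at the exocyclic C2=CH2 bond and at C4'–C5' (ring A: C1 quaternary, C2 methylidene carbon, C3 the CH–CH3 carbon; chain C1'–C5' from C1). Chain carbons C1'–C4' can be tied back onto C2 as a sacrificial cyclohexenone ring that locks C1 and C3 into one rigid bicycle. A single auxiliary-controlled Michael–aldol annulation of the (S)-1-phenylethylamine imine of 2,6-dimethylcyclohexanone with but-3-en-2-one forms C1–C1' and C2=C4', sets C1 by enamine face control and C3 by equilibration. Epoxide fragmentation then reopens the ring to the C2 ketone and a C3'–C4' alkyne, which carry the methylidene, the C3' methyl and the quinone.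

Key step: step 2

Remark: commercial 2,6-dimethylcyclohexanone is taken as its cis/trans mixture, which needs no separation because both α-centres equilibrate at the imine stage.

Step 1
Reactants: 1 2,6-dimethylcyclohexanone; 2 (S)-1-phenylethylamine
Product: 3 (1S)-N-(2,6-dimethylcyclohexylidene)-1-phenylethan-1-amine (ring methyl centres undefined)
Conditions: 2 (1.1 equiv), TsOH·H2O (1 mol %), toluene, reflux, Dean–Stark
Reagents that add atoms: none
Why: Acid-catalysed ketimine condensation driven by azeotropic removal of water; the ring methyl centres stay undefined because they equilibrate through the imine–enamine tautomers, and the S centre of the amine is not touched.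

Step 2
Reactants: 3 (1S)-N-(2,6-dimethylcyclohexylidene)-1-phenylethan-1-amine; 4 but-3-en-2-one
Product: 8 (4aR,8R)-4a,8-dimethyl-4,4a,5,6,7,8-hexahydronaphthalen-2(3H)-one, via adduct imine 5 (not isolated), via diketone 6 (not isolated), via ketol 7 (not isolated)
Conditions: 4 (1.3 equiv), THF, 40 °C; then 20% aq AcOH, rt; then KOH (excess), MeOH, 60 °C, one flask
Reagents that add atoms: none
Why: The imine reacts through its tetrasubstituted secondary enamine tautomer in an aza-ene-like conjugate addition to 4, the N–H being handed to the α-carbon of the enone in a compact six-membered transition state, and after hydrolysis of imine 5 the methyl ketone enolate of 6 adds to the ring carbonyl and ketol 7 loses water by an E1cB path. The closest known reaction type is the deracemising Michael addition of 1-phenylethylamine imines of 2-alkylcyclohexanones to electron-poor alkenes followed by aldol condensation, an asymmetric Robinson annulation. The one ring that closes does so in a 6-(enolendo)-exo-trig aldol mode, which is favoured, and only this fused ketol can dehydrate, so bridged aldols revert. The quaternary centre C1 (C4a of 8) is controlled by the (S)-1-phenylethyl group, whose phenyl ring shields one enamine face so that 4 should add to the other and give the R centre; the methine centre C3 (C8 of 8) is controlled thermodynamically, because as the γ-carbon of the enone it is equilibrated by KOH through the dienolate to the equatorial methyl trans to the angular methyl, the cis epimer suffering a syn-diaxial CH3/CH3 contact. The step needs face selectivity at a fully substituted enamine carbon and C- rather than N-alkylation; the concerted proton transfer secures C-alkylation, and since both α-carbons of the ketone carry a methyl group either enamine gives the same constitution, leaving only the auxiliary-controlled face choice.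

Step 3
Reactants: 8 (4aR,8R)-4a,8-dimethyl-4,4a,5,6,7,8-hexahydronaphthalen-2(3H)-one
Product: 9 (4aR,8R)-1,8a-epoxy-4a,8-dimethyloctahydronaphthalen-2(1H)-one (oxirane on either face)
Conditions: 30% aq H2O2, NaOH (0.3 equiv), MeOH, 0 °C to rt
Reagents that add atoms: hydrogen peroxide, OO
Why: Weitz–Scheffer nucleophilic epoxidation, in which hydroperoxide adds to the enone β-carbon C8a and the enolate closes the oxirane; the existing stereocentres are untouched and the oxirane configuration is irrelevant because both of its carbons lose their stereochemistry in step 4.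

Step 4
Reactants: 9 (4aR,8R)-1,8a-epoxy-4a,8-dimethyloctahydronaphthalen-2(1H)-one
Product: 11 (2R,6R)-2-(but-3-yn-1-yl)-2,6-dimethylcyclohexan-1-one, via epoxy tosylhydrazone 10 (not isolated)
Conditions: TsNHNH2 (1.1 equiv), AcOH/CH2Cl2 (1:1), −20 °C to rt
Reagents that add atoms: none
Why: Eschenmoser–Tanabe fragmentation, in which the α,β-epoxy tosylhydrazone opens to an alkoxy azoalkene that expels N2 and sulfinate with cleavage of the C1–C8a bond, which should deliver the ring ketone and the terminal alkyne under acid mild enough to leave the α-methine centre unepimerised.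

Step 5
Reactants: 11 (2R,6R)-2-(but-3-yn-1-yl)-2,6-dimethylcyclohexan-1-one
Product: 12 (1R,3R)-1-(but-3-yn-1-yl)-1,3-dimethyl-2-methylidenecyclohexane
Conditions: Zn, CH2Br2, TiCl4 (reagent pre-formed in THF, 0–5 °C), then 11, CH2Cl2, 0 °C to rt
Reagents that add atoms: dibromomethane, BrCBr
Why: Takai–Lombardo methylenation with a non-basic geminal zinc–titanium methylene reagent, chosen because it olefinates hindered, enolisable ketones without epimerising the adjacent C–H centre and should leave a terminal alkyne alone; no new stereocentre is formed.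

Step 6
Reactants: 13 1,2,4,5-tetramethoxybenzene
Product: 15 (2,3,5,6-tetramethoxyphenyl)methanol, via aryllithium 14 (not isolated)
Conditions: n-BuLi (1.05 equiv), THF, 0 °C; (CH2O)n, 0 °C to rt; H2O
Reagents that add atoms: formaldehyde (as paraformaldehyde), C=O
Why: Directed ortho-lithiation at a C–H flanked by two methoxy groups followed by addition of the aryllithium to formaldehyde; the two free positions of 13 are equivalent and one equivalent of base should stop at monolithiation.

Step 7
Reactants: 15 (2,3,5,6-tetramethoxyphenyl)methanol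
Product: 16 3-(chloromethyl)-1,2,4,5-tetramethoxybenzene
Conditions: SOCl2 (1.2 equiv), CH2Cl2, 0 °C; used crude
Reagents that add atoms: thionyl chloride, O=S(Cl)Cl
Why: Deoxychlorination of an electron-rich benzylic alcohol through its chlorosulfite, fast at 0 °C; the chloride is used at once to avoid solvolysis on storage.

Step 8
Reactants: 12 (1R,3R)-1-(but-3-yn-1-yl)-1,3-dimethyl-2-methylidenecyclohexane; 16 3-(chloromethyl)-1,2,4,5-tetramethoxybenzene
Product: 18 3-{(2E)-5-[(1R,3R)-1,3-dimethyl-2-methylidenecyclohexyl]-3-methylpent-2-en-1-yl}-1,2,4,5-tetramethoxybenzene, via alkenylalane 17 (not isolated)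
Conditions: AlMe3 (2 equiv), Cp2ZrCl2 (0.25 equiv), ClCH2CH2Cl, rt; excess AlMe3 removed in vacuo; then 16, Pd(PPh3)4 (5 mol %), THF, rt
Reagents that add atoms: trimethylaluminium, C[Al](C)C
Why: Zirconium-catalysed Negishi carboalumination adds CH3 and Al syn across the terminal alkyne with the methyl on the internal carbon, and cross-coupling of the alkenylalane with the benzylic chloride at zerovalent palladium proceeds with retention, which should fix the E trisubstituted alkene; the hindered 1,1-disubstituted alkene is inert to carboalumination.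

Step 9
Reactants: 18 3-{(2E)-5-[(1R,3R)-1,3-dimethyl-2-methylidenecyclohexyl]-3-methylpent-2-en-1-yl}-1,2,4,5-tetramethoxybenzene
Product: 19 3-{(2E)-5-[(1R,3R)-1,3-dimethyl-2-methylidenecyclohexyl]-3-methylpent-2-en-1-yl}-2,5-dimethoxycyclohexa-2,5-diene-1,4-dione
Conditions: (NH4)2Ce(NO3)6 (2.5 equiv), MeCN/H2O, 0 °C
Reagents that add atoms: water, O
Why: Oxidative demethylation of a para-dimethoxyarene by tetravalent cerium, in which water attacks the two methoxy-bearing carbons and methanol leaves; either para pair gives the same 2,5-dimethoxyquinone by symmetry, and the isolated alkenes should survive the short, cold exposure.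

Step 10
Reactants: 19 3-{(2E)-5-[(1R,3R)-1,3-dimethyl-2-methylidenecyclohexyl]-3-methylpent-2-en-1-yl}-2,5-dimethoxycyclohexa-2,5-diene-1,4-dione
Product: 20 2-hydroxy-5-methoxy-3-{(2E)-5-[(1R,3R)-1,3-dimethyl-2-methylidenecyclohexyl]-3-methylpent-2-en-1-yl}cyclohexa-2,5-diene-1,4-dione
Conditions: 1 M aq KOH, MeOH, 0 °C to rt; then cold 1 M aq HCl to pH 3
Reagents that add atoms: potassium hydroxide, [K+].[OH-]
Why: Saponification of a vinylogous ester by addition–elimination, in which hydroxide should attack the methoxy-bearing carbon next to the side chain because that methoxy is twisted out of conjugation and its vinylogous ester is the more electrophilic, and the resulting vinylogous carboxylate resists a second hydrolysis.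

Step 11
Reactants: 20 2-hydroxy-5-methoxy-3-{(2E)-5-[(1R,3R)-1,3-dimethyl-2-methylidenecyclohexyl]-3-methylpent-2-en-1-yl}cyclohexa-2,5-diene-1,4-dione; 21 3-methylbutan-1-amine
Product: 22 metachromin H, 2-hydroxy-3-{(2E)-5-[(1R,3R)-1,3-dimethyl-2-methylidenecyclohexyl]-3-methylpent-2-en-1-yl}-5-[(3-methylbutyl)amino]cyclohexa-2,5-diene-1,4-dione
Conditions: 21 (5 equiv), EtOH, rt to 40 °C
Reagents that add atoms: none
Why: Addition–elimination of the primary amine at the remaining vinylogous methyl ester (conjugate addition at the methoxy carbon, loss of methanol), the only electrophilic site left once the amine has deprotonated the hydroxyquinone half; this gives the vinylogous amide of the target.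

Compound list
1 | 2,6-dimethylcyclohexanone (cis/trans mixture) | CC1CCCC(C)C1=O | starting material
2 | (S)-1-phenylethylamine | C[C@H](N)c1ccccc1 | starting material
3 | (1S)-N-(2,6-dimethylcyclohexylidene)-1-phenylethan-1-amine (ring methyl centres undefined) | CC1CCCC(C)C1=N[C@@H](C)c1ccccc1 | intermediate
4 | but-3-en-2-one | C=CC(C)=O | starting material
5 | (1S)-N-[(2R)-2,6-dimethyl-2-(3-oxobutyl)cyclohexylidene]-1-phenylethan-1-amine (C6 undefined) | CC(=O)CC[C@@]1(C)CCCC(C)C1=N[C@@H](C)c1ccccc1 | intermediate
6 | (2R)-2,6-dimethyl-2-(3-oxobutyl)cyclohexan-1-one (C6 epimers) | CC(=O)CC[C@@]1(C)CCCC(C)C1=O | intermediate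
7 | (4aR)-8a-hydroxy-4a,8-dimethyloctahydronaphthalen-2(1H)-one (C8 and C8a undefined) | O=C1CC2(O)C(C)CCC[C@]2(C)CC1 | intermediate
8 | (4aR,8R)-4a,8-dimethyl-4,4a,5,6,7,8-hexahydronaphthalen-2(3H)-one | O=C1C=C2[C@H](C)CCC[C@]2(C)CC1 | intermediate
9 | (4aR,8R)-1,8a-epoxy-4a,8-dimethyloctahydronaphthalen-2(1H)-one (oxirane on either face) | O=C1C3OC32[C@H](C)CCC[C@]2(C)CC1 | intermediate
10 | N'-[(4aR,8R)-1,8a-epoxy-4a,8-dimethyloctahydronaphthalen-2(1H)-ylidene]-4-methylbenzenesulfonohydrazide | Cc1ccc(cc1)S(=O)(=O)NN=C1C3OC32[C@H](C)CCC[C@]2(C)CC1 | intermediate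
11 | (2R,6R)-2-(but-3-yn-1-yl)-2,6-dimethylcyclohexan-1-one | O=C1[C@H](C)CCC[C@]1(C)CCC#C | intermediate
12 | (1R,3R)-1-(but-3-yn-1-yl)-1,3-dimethyl-2-methylidenecyclohexane | C=C1[C@H](C)CCC[C@]1(C)CCC#C | intermediate
13 | 1,2,4,5-tetramethoxybenzene | COc1cc(OC)c(OC)cc1OC | starting material
14 | (2,3,5,6-tetramethoxyphenyl)lithium | [Li]c1c(OC)c(OC)cc(OC)c1OC | intermediate
15 | (2,3,5,6-tetramethoxyphenyl)methanol | OCc1c(OC)c(OC)cc(OC)c1OC | intermediate
16 | 3-(chloromethyl)-1,2,4,5-tetramethoxybenzene | ClCc1c(OC)c(OC)cc(OC)c1OC | intermediate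
17 | {(1E)-4-[(1R,3R)-1,3-dimethyl-2-methylidenecyclohexyl]-2-methylbut-1-en-1-yl}dimethylalumane | C=C1[C@H](C)CCC[C@]1(C)CC/C(C)=C/[Al](C)C | intermediate
18 | 3-{(2E)-5-[(1R,3R)-1,3-dimethyl-2-methylidenecyclohexyl]-3-methylpent-2-en-1-yl}-1,2,4,5-tetramethoxybenzene | C=C1[C@H](C)CCC[C@]1(C)CC/C(C)=C/Cc1c(OC)c(OC)cc(OC)c1OC | intermediate
19 | 3-{(2E)-5-[(1R,3R)-1,3-dimethyl-2-methylidenecyclohexyl]-3-methylpent-2-en-1-yl}-2,5-dimethoxycyclohexa-2,5-diene-1,4-dione | C=C1[C@H](C)CCC[C@]1(C)CC/C(C)=C/CC1=C(OC)C(=O)C=C(OC)C1=O | intermediate
20 | 2-hydroxy-5-methoxy-3-{(2E)-5-[(1R,3R)-1,3-dimethyl-2-methylidenecyclohexyl]-3-methylpent-2-en-1-yl}cyclohexa-2,5-diene-1,4-dione | C=C1[C@H](C)CCC[C@]1(C)CC/C(C)=C/CC1=C(O)C(=O)C=C(OC)C1=O | intermediate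
21 | 3-methylbutan-1-amine | CC(C)CCN | starting material
22 | metachromin H | C=C1[C@H](C)CCC[C@]1(C)CC/C(C)=C/CC1=C(O)C(=O)C=C(NCCC(C)C)C1=O | target

Total step count: 11. Longest linear sequence: 9 steps (steps 1–5 and 8–11); the arene branch (steps 6–7) joins at step 8.

Steps most likely to fail

Step 2. The aza-ene addition may stall at an enamine carbon that is fully substituted and flanked by a second α-methyl group, the auxiliary may discriminate the two enamine faces incompletely, or the γ-centre may not equilibrate fully. The fallback gives up auxiliary control and resolves instead. Setting out from 1 and 4, a classical base-mediated Michael addition (catalytic NaOEt, EtOH, −10 °C) would give the racemic diketone F1, and KOH in hot EtOH would cyclise, dehydrate and equilibrate it to the racemic trans-octalone F2. Preparative chromatography on a chiral stationary phase would then supply the (4aR,8R) enantiomer, and the route is rejoined at 8.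

Step 5. Attack of the zinc–titanium reagent on a carbonyl flanked by a quaternary and a tertiary carbon may be too slow, the acetylenic C–H may consume the reagent, and forcing the reaction invites enolisation and loss of the methine configuration. The fallback removes the alkyne before the methylenation. Setting out from 11, NaBH4 in MeOH would give the alkynol F3 (carbinol epimers, which do not matter). Carboalumination as in step 8, with one extra equivalent of AlMe3 for the hydroxyl group, would give the bis-aluminated intermediate F4, and coupling with 16 under Pd(PPh3)4 followed by aqueous work-up would give the aryl alcohol F5. Dess–Martin periodinane would return the ketone F6 under neutral conditions. The more reactive, non-basic titanium methylidene source Cp2Ti(CH2)(Cl)AlMe2, now with no alkyne present, would then methylenate F6, and the route is rejoined at 18.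

Step 10. Hydroxide may attack the other vinylogous ester, or hydrolyse both methoxy groups. The fallback reverses the order of the two substitutions. Setting out from 19, amine 21 in EtOH would first exchange the unhindered methoxy group on the C–H side of the quinone and give the aminomethoxyquinone F7, a planar hydrogen-bonded vinylogous amide. Mild hydrolysis of the one remaining vinylogous ester (aq LiOH, THF, then dilute acid) would then give the target, so the route is rejoined at 22.

Further compounds
F1 | step 2 | racemic 2,6-dimethyl-2-(3-oxobutyl)cyclohexan-1-one (diastereomer mixture) | CC(=O)CCC1(C)CCCC(C)C1=O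
F2 | step 2 | racemic (4aR*,8R*)-4a,8-dimethyl-4,4a,5,6,7,8-hexahydronaphthalen-2(3H)-one | O=C1C=C2[C@H](C)CCC[C@]2(C)CC1.O=C1C=C2[C@@H](C)CCC[C@@]2(C)CC1
F3 | step 5 | (2R,6R)-2-(but-3-yn-1-yl)-2,6-dimethylcyclohexan-1-ol (C1 epimers) | OC1[C@H](C)CCC[C@]1(C)CCC#C
F4 | step 5 | O-dimethylaluminium alkoxide of the (E)-alkenyldimethylalane derived from F3 | C[Al](C)OC1[C@H](C)CCC[C@]1(C)CC/C(C)=C/[Al](C)C
F5 | step 5 | (2R,6R)-2,6-dimethyl-2-[(3E)-3-methyl-5-(2,3,5,6-tetramethoxyphenyl)pent-3-en-1-yl]cyclohexan-1-ol (C1 epimers) | OC1[C@H](C)CCC[C@]1(C)CC/C(C)=C/Cc1c(OC)c(OC)cc(OC)c1OC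
F6 | step 5 | (2R,6R)-2,6-dimethyl-2-[(3E)-3-methyl-5-(2,3,5,6-tetramethoxyphenyl)pent-3-en-1-yl]cyclohexan-1-one | O=C1[C@H](C)CCC[C@]1(C)CC/C(C)=C/Cc1c(OC)c(OC)cc(OC)c1OC
F7 | step 10 | 2-methoxy-5-[(3-methylbutyl)amino]-3-{(2E)-5-[(1R,3R)-1,3-dimethyl-2-methylidenecyclohexyl]-3-methylpent-2-en-1-yl}cyclohexa-2,5-diene-1,4-dione | C=C1[C@H](C)CCC[C@]1(C)CC/C(C)=C/CC1=C(OC)C(=O)C=C(NCCC(C)C)C1=O
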